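**Retrosynthetic overview** (carotenoid numbering; ring A = acetylenic ring C1–C6, ring B = ε ring C1′–C6′)
1. Two E-selective Wittig olefinations (C11=C12 first, C11′=C12′ last) cut the C40 chain into the ring A C15 tributylphosphonium salt, the commercial C10 trienedial and the ring B C15 tributylphosphonium salt.
2. Ring B unit: from (R)-α-ionone (C6′ bought) by Horner–Wadsworth–Emmons extension, allylic oxidation at C3′ and face-selective hydride reduction (sets C3′).
3. Ring A unit: Sonogashira coupling of (E)-3-methylpent-2-en-4-yn-1-ol with the C5=C6 enol triflate of a (4R,6S)-4-silyloxy-2,2,6-trimethylcyclohexanone; C1 is quaternary, so the ketone can enolise only toward C5.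
4. Key disconnection, C2–C3 of ring A: the carbinol C3 and C6 (a ketone, later the enyne carbon) are 1,4-related through C2 and the quaternary C1(CH3)2, a γ-hydroxy ketone. C2 is stored as a homoenolate in a temporary C2–C6 cyclopropane bond (siloxycyclopropane, not in the target) and released onto the C3 aldehyde; the C5 methyl stereocentre (Evans alkylation, erased at the triflate stage) steers C3.
5. Ring order: ring A is the only ring built (step 7); ring B comes intact from α-ionone.

Key step: step 7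

Assumption: (R)-(+)-α-ionone of high enantiomeric purity (natural grade) is taken as the commercial source of C6′; with racemic material the ring B branch would need a resolution before step 13.

**Ring A branch**

Step 1
Reactants: 1 (4R)-4-benzyl-3-propanoyl-1,3-oxazolidin-2-one
Product: 3 (4R)-4-benzyl-3-[(2S)-2-methylpent-4-enoyl]-1,3-oxazolidin-2-one, via sodium Z-enolate 2 (not isolated)
Conditions: NaN(SiMe3)2 (1.1 equiv), THF, −78 °C; allyl iodide (3 equiv), −78 → −45 °C
Reagents that add atoms: allyl iodide, C=CCI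
Why: Evans asymmetric alkylation: the chelated Z-enolate is shielded on one face by the benzyl group, so allyl iodide should enter from the other face and set the (S) centre that becomes C5 of ring A.

Step 2
Reactants: 3 (4R)-4-benzyl-3-[(2S)-2-methylpent-4-enoyl]-1,3-oxazolidin-2-one
Product: 4 (2S)-N-methoxy-N,2-dimethylpent-4-enamide
Conditions: MeONHMe·HCl (3 equiv), AlMe3 (3 equiv), CH2Cl2, −15 °C → rt
Reagents that add atoms: N,O-dimethylhydroxylamine hydrochloride, CNOC.Cl
Why: Weinreb transamination of the imide by the aluminium amide should transfer the exocyclic acyl group without enolising the α-centre, and the auxiliary is recovered.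

Step 3
Reactants: 4 (2S)-N-methoxy-N,2-dimethylpent-4-enamide
Product: 5 (4S)-2,4-dimethylhepta-1,6-dien-3-one
Conditions: CH2=C(CH3)MgBr (1.5 equiv), THF, −20 → 0 °C; inverse quench into cold aqueous NH4Cl
Reagents that add atoms: isopropenylmagnesium bromide, C=C(C)[Mg]Br
Why: Weinreb ketone synthesis: the N-methoxy-N-methylamide takes up only one equivalent of the Grignard reagent, so the isopropenyl ketone should form with the α-centre intact, and the cold inverse quench keeps the liberated amine from adding to the enone.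

Step 4
Reactants: 5 (4S)-2,4-dimethylhepta-1,6-dien-3-one
Product: 6 triethyl{[(4S)-2,4-dimethylhepta-2,6-dien-3-yl]oxy}silane
Conditions: Et3SiH (1.2 equiv), RhCl(PPh3)3 (1 mol %), benzene, rt → 50 °C
Reagents that add atoms: triethylsilane, CC[SiH](CC)CC
Why: Rhodium-catalysed 1,4-hydrosilylation of the enone puts silicon on oxygen and hydrogen on the terminal CH2, so the tetrasubstituted enol ether toward C1 forms regiospecifically and without base, which could not tell C1–H from C5–H; the isolated vinyl group should react more slowly.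

Step 5
Reactants: 6 triethyl{[(4S)-2,4-dimethylhepta-2,6-dien-3-yl]oxy}silane
Product: 7 triethyl({2,2-dimethyl-1-[(2S)-pent-4-en-2-yl]cyclopropyl}oxy)silane (both epimers at the cyclopropane carbinol carbon)
Conditions: Et2Zn (1.5 equiv), CH2I2 (1.5 equiv), CH2Cl2, 0 °C → rt
Reagents that add atoms: diiodomethane, ICI
Why: Simmons–Smith cyclopropanation in the Furukawa modification: the electrophilic zinc carbenoid should prefer the electron-rich silyl enol ether to the monosubstituted alkene and installs the temporary C2–C6 bond; the new carbinol centre forms as a mixture that converges in step 7.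

Step 6
Reactants: 7 triethyl({2,2-dimethyl-1-[(2S)-pent-4-en-2-yl]cyclopropyl}oxy)silane
Product: 9 (3S)-3-{2,2-dimethyl-1-[(triethylsilyl)oxy]cyclopropyl}butanal, via ozonide 8 (not isolated)
Conditions: O3, CH2Cl2, −78 °C (Sudan red 7B as end-point indicator); PPh3 (1.2 equiv), −78 °C → rt
Reagents that add atoms: ozone, [O-][O+]=O
Why: Ozonolysis with reductive work-up cleaves only the vinyl group and unmasks the C3 aldehyde; the siloxycyclopropane has no π bond and should survive the neutral, cold conditions.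

Step 7
Reactants: 9 (3S)-3-{2,2-dimethyl-1-[(triethylsilyl)oxy]cyclopropyl}butanal
Product: 12 (4R,6S)-4-hydroxy-2,2,6-trimethylcyclohexan-1-one, via trichlorotitanium homoenolate 10 (not isolated), via trichlorotitanium alkoxide 11 (not isolated)
Conditions: TiCl4 (1.1 equiv), 2,6-di-tert-butylpyridine (0.2 equiv), CH2Cl2, −78 → −30 °C; then cold water
Reagents that add atoms: none
Why: Proposed new method: TiCl4 should cleave the siloxycyclopropane of 9 at the C2–C6 bond, the only bond that joins the carbinol carbon to a CH2 group, with loss of Et3SiCl, to give the ketone homoenolate 10, a neopentyl-type alkyltitanium trichloride that has no β-hydrogen and cannot enolise toward C2 because C1 is quaternary; its C2–Ti bond then adds to the titanium-activated aldehyde carbon C3 of the same molecule to give alkoxide 11. The closest known reaction type is the TiCl4-mediated homoaldol addition of ester homoenolates, generated from 1-alkoxy-1-siloxycyclopropanes, to aldehydes, which has not been shown for a ketone-derived siloxycyclopropane or as a ring closure. Ring A closes through the C2–C3 bond in a 6-exo-trig mode, helped by the gem-dimethyl group at C1 (Thorpe–Ingold effect). The new stereocentre C3 is controlled by C5: in the chair-like transition state the C5 methyl group is equatorial and the metal-bound oxygen on C3 goes equatorial to avoid the axial C1 methyl group (1,3-diaxial), so the (5S) substrate should give the 3,5-cis, (3R) product, while both epimers of 9 at the cyclopropane carbinol carbon converge because that carbon becomes the C6 carbonyl. The step needs regioselective ring opening, secured by the quaternary C1, and aldehyde-over-ketone selectivity, secured by the character of alkyltitanium trichlorides and by the fact that attack on the ketone would only return the cyclopropanolate. Low temperature and the hindered pyridine base should keep protonolysis of the C2–Ti bond and epimerisation at C5 slow.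

Step 8
Reactants: 12 (4R,6S)-4-hydroxy-2,2,6-trimethylcyclohexan-1-one
Product: 13 (4R,6S)-4-[(tert-butyldimethylsilyl)oxy]-2,2,6-trimethylcyclohexan-1-one
Conditions: TBSCl (1.3 equiv), imidazole (2.5 equiv), DMF, rt
Reagents that add atoms: tert-butyldimethylsilyl chloride, CC(C)(C)[Si](C)(C)Cl
Why: Standard silylation of the unhindered secondary alcohol; the ether should survive amide base, cross-coupling, bromination and ylide chemistry.

Step 9
Reactants: 13 (4R,6S)-4-[(tert-butyldimethylsilyl)oxy]-2,2,6-trimethylcyclohexan-1-one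
Product: 15 (4R)-4-[(tert-butyldimethylsilyl)oxy]-2,6,6-trimethylcyclohex-1-en-1-yl trifluoromethanesulfonate, via lithium enolate 14 (not isolated)
Conditions: LiN(i-Pr)2 (1.3 equiv), THF, −78 → 0 °C; PhNTf2 (1.3 equiv), −78 °C → rt
Reagents that add atoms: N-phenylbis(trifluoromethanesulfonimide), O=S(=O)(N(c1ccccc1)S(=O)(=O)C(F)(F)F)C(F)(F)F
Why: Enolate O-triflation, known for 2,2,6-trimethylcyclohexanone: deprotonation is possible only at C5 because C1 is quaternary, so the C5=C6 double bond of ring A is fixed and the auxiliary stereocentre C5 is erased, while C3 is untouched.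

Step 10
Reactants: 15 (4R)-4-[(tert-butyldimethylsilyl)oxy]-2,6,6-trimethylcyclohex-1-en-1-yl trifluoromethanesulfonate; 16 (2E)-3-methylpent-2-en-4-yn-1-ol
Product: 17 (2E)-5-{(4R)-4-[(tert-butyldimethylsilyl)oxy]-2,6,6-trimethylcyclohex-1-en-1-yl}-3-methylpent-2-en-4-yn-1-ol
Conditions: Pd(PPh3)4 (5 mol %), CuI (10 mol %), i-Pr2NH (3 equiv), DMF, 50 °C, argon
Reagents that add atoms: none
Why: Sonogashira coupling of the enol triflate with the terminal alkyne should join C6 to C7 and carry the bought 9E geometry through unchanged; the free allylic alcohol is tolerated.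

Step 11
Reactants: 17 (2E)-5-{(4R)-4-[(tert-butyldimethylsilyl)oxy]-2,6,6-trimethylcyclohex-1-en-1-yl}-3-methylpent-2-en-4-yn-1-ol
Product: 19 tributyl[(2E)-5-{(4R)-4-[(tert-butyldimethylsilyl)oxy]-2,6,6-trimethylcyclohex-1-en-1-yl}-3-methylpent-2-en-4-yn-1-yl]phosphonium bromide, via allylic bromide 18 (not isolated)
Conditions: PBr3 (0.4 equiv), pyridine (0.1 equiv), Et2O, −20 °C; cold aqueous NaHCO3 wash; PBu3 (1.1 equiv), EtOAc, 0 °C → rt
Reagents that add atoms: phosphorus tribromide, BrP(Br)Br; tributylphosphine, CCCCP(CCCC)CCCC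
Why: Buffered low-temperature bromination of the primary allylic alcohol followed at once by SN2 quaternisation with the strongly nucleophilic PBu3 should give the salt before the allylic bromide can ionise and scramble the C9=C10 geometry.

Step 12
Reactants: 19 tributyl[(2E)-5-{(4R)-4-[(tert-butyldimethylsilyl)oxy]-2,6,6-trimethylcyclohex-1-en-1-yl}-3-methylpent-2-en-4-yn-1-yl]phosphonium bromide; 20 (2E,4E,6E)-2,7-dimethylocta-2,4,6-trienedial
Product: 22 (2E,4E,6E,8E,10E)-13-{(4R)-4-[(tert-butyldimethylsilyl)oxy]-2,6,6-trimethylcyclohex-1-en-1-yl}-2,7,11-trimethyltrideca-2,4,6,8,10-pentaen-12-ynal, via ylide 21 (not isolated)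
Conditions: KOt-Bu (1.05 equiv), THF, −78 °C; added to 20 (3 equiv), THF, −78 → 0 °C, dark
Reagents that add atoms: none
Why: Wittig olefination: allylic trialkylphosphonium ylides are E-selective, so C11=C12 should form E without a later isomerisation that would endanger the thermodynamically disfavoured 9E enyne, and the excess of the symmetric dialdehyde favours mono-olefination.

**Ring B branch**

Step 13
Reactants: 23 (3E)-4-[(1R)-2,6,6-trimethylcyclohex-2-en-1-yl]but-3-en-2-one ((R)-α-ionone)
Product: 24 ethyl (2E,4E)-3-methyl-5-[(1R)-2,6,6-trimethylcyclohex-2-en-1-yl]penta-2,4-dienoate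
Conditions: (EtO)2P(O)CH2CO2Et (2 equiv), NaH (1.9 equiv), THF, 0 → 45 °C; minor 2Z isomer removed by chromatography
Reagents that add atoms: triethyl phosphonoacetate, CCOC(=O)CP(=O)(OCC)OCC
Why: Horner–Wadsworth–Emmons olefination of the methyl ketone should give mainly the 2E ester (C9′=C10′), and the stabilised phosphonate anion is too weak a base to remove the γ-hydrogen at C6′, so no racemisation or shift to the β-isomer is expected.

Step 14
Reactants: 24 ethyl (2E,4E)-3-methyl-5-[(1R)-2,6,6-trimethylcyclohex-2-en-1-yl]penta-2,4-dienoate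
Product: 25 ethyl (2E,4E)-3-methyl-5-[(1R)-2,6,6-trimethyl-4-oxocyclohex-2-en-1-yl]penta-2,4-dienoate
Conditions: t-BuOOH (70% in water, 5 equiv), dirhodium tetrakis(caprolactamate) Rh2(C6H10NO)4 (1 mol %), K2CO3 (0.5 equiv), CH2Cl2, rt
Reagents that add atoms: tert-butyl hydroperoxide, CC(C)(C)OO
Why: Peroxyl-radical allylic C–H oxidation should take the only secondary allylic CH2 (C3′) to the enone, since C6′–H is shielded by the gem-dimethyl group and the C5′ methyl group and the side-chain methyl is deactivated by the dienoate.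

Step 15
Reactants: 25 ethyl (2E,4E)-3-methyl-5-[(1R)-2,6,6-trimethyl-4-oxocyclohex-2-en-1-yl]penta-2,4-dienoate
Product: 26 ethyl (2E,4E)-5-[(1R,4R)-4-hydroxy-2,6,6-trimethylcyclohex-2-en-1-yl]-3-methylpenta-2,4-dienoate
Conditions: LiBH(s-Bu)3 (1.2 equiv), THF, −78 °C; aqueous NH4Cl
Reagents that add atoms: none
Why: 1,2-Reduction of the β,β-disubstituted enone by a bulky hydride: allylic strain with the C5′ methyl group holds the C6′ side chain pseudo-axial, the C1′ methyl group anti to it blocks the opposite face of the C3′ carbonyl, so hydride should enter syn to the chain and leave the C3′–OH trans to it, (3′R); the ester is inert at −78 °C.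

Step 16
Reactants: 26 ethyl (2E,4E)-5-[(1R,4R)-4-hydroxy-2,6,6-trimethylcyclohex-2-en-1-yl]-3-methylpenta-2,4-dienoate
Product: 27 ethyl (2E,4E)-5-{(1R,4R)-4-[(tert-butyldimethylsilyl)oxy]-2,6,6-trimethylcyclohex-2-en-1-yl}-3-methylpenta-2,4-dienoate
Conditions: TBSCl (1.3 equiv), imidazole (2.5 equiv), DMF, rt
Reagents that add atoms: tert-butyldimethylsilyl chloride, CC(C)(C)[Si](C)(C)Cl
Why: Silylation protects the acid-sensitive allylic C3′–OH through bromination and ylide formation.

Step 17
Reactants: 27 ethyl (2E,4E)-5-{(1R,4R)-4-[(tert-butyldimethylsilyl)oxy]-2,6,6-trimethylcyclohex-2-en-1-yl}-3-methylpenta-2,4-dienoate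
Product: 28 (2E,4E)-5-{(1R,4R)-4-[(tert-butyldimethylsilyl)oxy]-2,6,6-trimethylcyclohex-2-en-1-yl}-3-methylpenta-2,4-dien-1-ol
Conditions: i-Bu2AlH (2.5 equiv), CH2Cl2, −78 °C; aqueous potassium sodium tartrate
Reagents that add atoms: none
Why: Aluminium hydride 1,2-reduction of the dienoate should give the dienyl alcohol without touching the double bonds or the silyl ether.

Step 18
Reactants: 28 (2E,4E)-5-{(1R,4R)-4-[(tert-butyldimethylsilyl)oxy]-2,6,6-trimethylcyclohex-2-en-1-yl}-3-methylpenta-2,4-dien-1-ol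
Product: 30 tributyl[(2E,4E)-5-{(1R,4R)-4-[(tert-butyldimethylsilyl)oxy]-2,6,6-trimethylcyclohex-2-en-1-yl}-3-methylpenta-2,4-dien-1-yl]phosphonium bromide, via allylic bromide 29 (not isolated)
Conditions: PBr3 (0.4 equiv), pyridine (0.1 equiv), Et2O, −20 °C; cold aqueous NaHCO3 wash; PBu3 (1.1 equiv), EtOAc, 0 °C → rt
Reagents that add atoms: phosphorus tribromide, BrP(Br)Br; tributylphosphine, CCCCP(CCCC)CCCC
Why: As in step 11, buffered bromination and immediate SN2 capture by PBu3 should give the salt without strong acid, which would ionise the allylic C3′ position of ring B.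

**Assembly**

Step 19
Reactants: 30 tributyl[(2E,4E)-5-{(1R,4R)-4-[(tert-butyldimethylsilyl)oxy]-2,6,6-trimethylcyclohex-2-en-1-yl}-3-methylpenta-2,4-dien-1-yl]phosphonium bromide; 22 (2E,4E,6E,8E,10E)-13-{(4R)-4-[(tert-butyldimethylsilyl)oxy]-2,6,6-trimethylcyclohex-1-en-1-yl}-2,7,11-trimethyltrideca-2,4,6,8,10-pentaen-12-ynal
Product: 32 (3R,3′R,6′R)-3,3′-bis[(tert-butyldimethylsilyl)oxy]-7,8-didehydro-β,ε-carotene, via ylide 31 (not isolated)
Conditions: KOt-Bu (1.1 equiv), THF, −78 °C; 22 (0.9 equiv), −78 → 0 °C, dark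
Reagents that add atoms: none
Why: Second Wittig olefination with an E-selective allylic tributylphosphonium ylide should form C11′=C12′ as the E isomer and complete the C40 chain under base-only conditions that leave both silyl ethers and the 9E enyne alone.

Step 20
Reactants: 32 (3R,3′R,6′R)-3,3′-bis[(tert-butyldimethylsilyl)oxy]-7,8-didehydro-β,ε-carotene
Product: 33 (3R,3′R,6′R)-7,8-didehydro-β,ε-carotene-3,3′-diol
Conditions: Bu4NF (4 equiv), AcOH (4 equiv), THF, rt, dark, argon
Reagents that add atoms: none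
Why: Buffered fluoride desilylation should free both hydroxyl groups without acid, so the allylic C3′–OH neither epimerises nor eliminates and the polyene is not isomerised.

**Compound list**
1 | (4R)-4-benzyl-3-propanoyl-1,3-oxazolidin-2-one | CCC(=O)N1[C@H](Cc2ccccc2)COC1=O | starting material
2 | sodium Z-enolate of 1 | [Na+].C/C=C(\[O-])N1[C@H](Cc2ccccc2)COC1=O | intermediate
3 | (4R)-4-benzyl-3-[(2S)-2-methylpent-4-enoyl]-1,3-oxazolidin-2-one | C=CC[C@H](C)C(=O)N1[C@H](Cc2ccccc2)COC1=O | intermediate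
4 | (2S)-N-methoxy-N,2-dimethylpent-4-enamide | C=CC[C@H](C)C(=O)N(C)OC | intermediate
5 | (4S)-2,4-dimethylhepta-1,6-dien-3-one | C=CC[C@H](C)C(=O)C(C)=C | intermediate
6 | triethyl{[(4S)-2,4-dimethylhepta-2,6-dien-3-yl]oxy}silane | C=CC[C@H](C)C(O[Si](CC)(CC)CC)=C(C)C | intermediate
7 | triethyl({2,2-dimethyl-1-[(2S)-pent-4-en-2-yl]cyclopropyl}oxy)silane, both epimers at the carbinol carbon | C=CC[C@H](C)C1(O[Si](CC)(CC)CC)CC1(C)C | intermediate
8 | 3-{(2S)-2-[2,2-dimethyl-1-(triethylsilyloxy)cyclopropyl]propyl}-1,2,4-trioxolane (ozonide) | C1OC(C[C@H](C)C2(O[Si](CC)(CC)CC)CC2(C)C)OO1 | intermediate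
9 | (3S)-3-{2,2-dimethyl-1-[(triethylsilyl)oxy]cyclopropyl}butanal | O=CC[C@H](C)C1(O[Si](CC)(CC)CC)CC1(C)C | intermediate
10 | trichloro[(4S)-2,2,4-trimethyl-3,6-dioxohexyl]titanium (homoenolate) | O=CC[C@H](C)C(=O)C(C)(C)C[Ti](Cl)(Cl)Cl | intermediate
11 | trichlorotitanium alkoxide of 12 | C[C@H]1C[C@@H](O[Ti](Cl)(Cl)Cl)CC(C)(C)C1=O | intermediate
12 | (4R,6S)-4-hydroxy-2,2,6-trimethylcyclohexan-1-one | C[C@H]1C[C@@H](O)CC(C)(C)C1=O | intermediate
13 | (4R,6S)-4-[(tert-butyldimethylsilyl)oxy]-2,2,6-trimethylcyclohexan-1-one | C[C@H]1C[C@@H](O[Si](C)(C)C(C)(C)C)CC(C)(C)C1=O | intermediate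
14 | lithium (4R)-4-[(tert-butyldimethylsilyl)oxy]-2,6,6-trimethylcyclohex-1-en-1-olate | [Li+].[O-]C1=C(C)C[C@@H](O[Si](C)(C)C(C)(C)C)CC1(C)C | intermediate
15 | (4R)-4-[(tert-butyldimethylsilyl)oxy]-2,6,6-trimethylcyclohex-1-en-1-yl trifluoromethanesulfonate | FC(F)(F)S(=O)(=O)OC1=C(C)C[C@@H](O[Si](C)(C)C(C)(C)C)CC1(C)C | intermediate
16 | (2E)-3-methylpent-2-en-4-yn-1-ol | OC/C=C(\C)C#C | starting material
17 | (2E)-5-{(4R)-4-[(tert-butyldimethylsilyl)oxy]-2,6,6-trimethylcyclohex-1-en-1-yl}-3-methylpent-2-en-4-yn-1-ol | OC/C=C(\C)C#CC1=C(C)C[C@@H](O[Si](C)(C)C(C)(C)C)CC1(C)C | intermediate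
18 | {[(1R)-4-[(3E)-5-bromo-3-methylpent-3-en-1-yn-1-yl]-3,5,5-trimethylcyclohex-3-en-1-yl]oxy}(tert-butyl)dimethylsilane (allylic bromide) | BrC/C=C(\C)C#CC1=C(C)C[C@@H](O[Si](C)(C)C(C)(C)C)CC1(C)C | intermediate
19 | tributyl[(2E)-5-{(4R)-4-[(tert-butyldimethylsilyl)oxy]-2,6,6-trimethylcyclohex-1-en-1-yl}-3-methylpent-2-en-4-yn-1-yl]phosphonium bromide | [Br-].CCCC[P+](CCCC)(CCCC)C/C=C(\C)C#CC1=C(C)C[C@@H](O[Si](C)(C)C(C)(C)C)CC1(C)C | intermediate
20 | (2E,4E,6E)-2,7-dimethylocta-2,4,6-trienedial | O=C/C(C)=C/C=C/C=C(C)/C=O | starting material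
21 | ylide of 19 | CCCC[P+](CCCC)(CCCC)[CH-]/C=C(\C)C#CC1=C(C)C[C@@H](O[Si](C)(C)C(C)(C)C)CC1(C)C | intermediate
22 | (2E,4E,6E,8E,10E)-13-{(4R)-4-[(tert-butyldimethylsilyl)oxy]-2,6,6-trimethylcyclohex-1-en-1-yl}-2,7,11-trimethyltrideca-2,4,6,8,10-pentaen-12-ynal | O=C/C(C)=C/C=C/C=C(C)/C=C/C=C(\C)C#CC1=C(C)C[C@@H](O[Si](C)(C)C(C)(C)C)CC1(C)C | intermediate
23 | (3E)-4-[(1R)-2,6,6-trimethylcyclohex-2-en-1-yl]but-3-en-2-one, (R)-α-ionone | CC1=CCCC(C)(C)[C@H]1/C=C/C(C)=O | starting material
24 | ethyl (2E,4E)-3-methyl-5-[(1R)-2,6,6-trimethylcyclohex-2-en-1-yl]penta-2,4-dienoate | CC1=CCCC(C)(C)[C@H]1/C=C/C(C)=C/C(=O)OCC | intermediate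
25 | ethyl (2E,4E)-3-methyl-5-[(1R)-2,6,6-trimethyl-4-oxocyclohex-2-en-1-yl]penta-2,4-dienoate | CC1=CC(=O)CC(C)(C)[C@H]1/C=C/C(C)=C/C(=O)OCC | intermediate
26 | ethyl (2E,4E)-5-[(1R,4R)-4-hydroxy-2,6,6-trimethylcyclohex-2-en-1-yl]-3-methylpenta-2,4-dienoate | CC1=C[C@H](O)CC(C)(C)[C@H]1/C=C/C(C)=C/C(=O)OCC | intermediate
27 | ethyl (2E,4E)-5-{(1R,4R)-4-[(tert-butyldimethylsilyl)oxy]-2,6,6-trimethylcyclohex-2-en-1-yl}-3-methylpenta-2,4-dienoate | CC1=C[C@H](O[Si](C)(C)C(C)(C)C)CC(C)(C)[C@H]1/C=C/C(C)=C/C(=O)OCC | intermediate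
28 | (2E,4E)-5-{(1R,4R)-4-[(tert-butyldimethylsilyl)oxy]-2,6,6-trimethylcyclohex-2-en-1-yl}-3-methylpenta-2,4-dien-1-ol | CC1=C[C@H](O[Si](C)(C)C(C)(C)C)CC(C)(C)[C@H]1/C=C/C(C)=C/CO | intermediate
29 | {[(1R,4R)-4-[(1E,3E)-5-bromo-3-methylpenta-1,3-dien-1-yl]-3,5,5-trimethylcyclohex-2-en-1-yl]oxy}(tert-butyl)dimethylsilane (allylic bromide) | CC1=C[C@H](O[Si](C)(C)C(C)(C)C)CC(C)(C)[C@H]1/C=C/C(C)=C/CBr | intermediate
30 | tributyl[(2E,4E)-5-{(1R,4R)-4-[(tert-butyldimethylsilyl)oxy]-2,6,6-trimethylcyclohex-2-en-1-yl}-3-methylpenta-2,4-dien-1-yl]phosphonium bromide | [Br-].CC1=C[C@H](O[Si](C)(C)C(C)(C)C)CC(C)(C)[C@H]1/C=C/C(C)=C/C[P+](CCCC)(CCCC)CCCC | intermediate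
31 | ylide of 30 | CC1=C[C@H](O[Si](C)(C)C(C)(C)C)CC(C)(C)[C@H]1/C=C/C(C)=C/[CH-][P+](CCCC)(CCCC)CCCC | intermediate
32 | (3R,3′R,6′R)-3,3′-bis[(tert-butyldimethylsilyl)oxy]-7,8-didehydro-β,ε-carotene | CC1=C[C@H](O[Si](C)(C)C(C)(C)C)CC(C)(C)[C@H]1/C=C/C(C)=C/C=C/C(C)=C/C=C/C=C(C)/C=C/C=C(\C)C#CC1=C(C)C[C@@H](O[Si](C)(C)C(C)(C)C)CC1(C)C | intermediate
33 | (3R,3′R,6′R)-7,8-didehydro-β,ε-carotene-3,3′-diol | CC1=C[C@H](O)CC(C)(C)[C@H]1/C=C/C(C)=C/C=C/C(C)=C/C=C/C=C(C)/C=C/C=C(\C)C#CC1=C(C)C[C@@H](O)CC1(C)C | target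

**Totals**
Total step count: 20. Longest linear sequence: 14 steps (steps 1–12, 19, 20).

**Steps most likely to fail**

Step 7. What may go wrong: the C2–titanium bond, or the cyclopropane itself, is protonated to a tert-butyl ketone before the carbon–carbon bond forms, or the addition runs through a non-chair geometry so that facial selectivity at C3 is lost. The fallback uses known chemistry, sets out from 7 and comes back at 12. Siloxycyclopropane 7 is opened at its CH2 corner with N-iodosuccinimide (CH2Cl2, 0 °C) to (4S)-1-iodo-2,2,4-trimethylhept-6-en-3-one F1, whose quaternary α-carbon rules out loss of HI. Oxidative cleavage of the vinyl group (catalytic OsO4, NaIO4, 2,6-lutidine, dioxane–water) gives (3S)-6-iodo-3,5,5-trimethyl-4-oxohexanal F2. An alkyl Nozaki–Hiyama–Kishi cyclisation (CrCl2, catalytic cobalt phthalocyanine Co(C32H16N8), DMF, rt), selective for aldehydes over ketones, then closes the same C2–C3 bond and gives 12.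

Step 5. What may go wrong: methylene transfer to the terminal vinyl group competes with the hindered tetrasubstituted enol ether, so chemoselectivity is lost. The fallback sets out from 5 and comes back at 7. Conjugate reduction of enone 5 with LiBH(s-Bu)3 (THF, −78 °C) gives lithium (4S)-2,4-dimethylhepta-2,6-dien-3-olate F3 in the flask. The samarium carbenoid from CH2I2 and SmI2, which attacks metal enolates and leaves isolated alkenes alone, converts it to 2,2-dimethyl-1-[(2S)-pent-4-en-2-yl]cyclopropan-1-ol F4. Silylation (Et3SiOTf, 2,6-lutidine, CH2Cl2, −78 °C) gives 7.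

Step 15. What may go wrong: hydride is delivered to the other face of the C3′ carbonyl (poor facial selectivity), which gives the cis alcohol. The fallback sets out from 25 and comes back at 26. Luche reduction (NaBH4, CeCl3, MeOH, −20 °C), or whatever reagent favours that face, gives ethyl (2E,4E)-5-[(1R,4S)-4-hydroxy-2,6,6-trimethylcyclohex-2-en-1-yl]-3-methylpenta-2,4-dienoate F5. Mitsunobu esterification with inversion (4-nitrobenzoic acid, PPh3, diisopropyl azodicarboxylate, toluene, 0 °C) gives (1R,4R)-4-[(1E,3E)-5-ethoxy-3-methyl-5-oxopenta-1,3-dien-1-yl]-3,5,5-trimethylcyclohex-2-en-1-yl 4-nitrobenzoate F6. Ethanolysis (K2CO3, EtOH, rt) gives 26.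

**Further compounds**
F1 | step 7 | (4S)-1-iodo-2,2,4-trimethylhept-6-en-3-one | C=CC[C@H](C)C(=O)C(C)(C)CI
F2 | step 7 | (3S)-6-iodo-3,5,5-trimethyl-4-oxohexanal | O=CC[C@H](C)C(=O)C(C)(C)CI
F3 | step 5 | lithium (4S)-2,4-dimethylhepta-2,6-dien-3-olate | [Li+].C=CC[C@H](C)C([O-])=C(C)C
F4 | step 5 | 2,2-dimethyl-1-[(2S)-pent-4-en-2-yl]cyclopropan-1-ol | C=CC[C@H](C)C1(O)CC1(C)C
F5 | step 15 | ethyl (2E,4E)-5-[(1R,4S)-4-hydroxy-2,6,6-trimethylcyclohex-2-en-1-yl]-3-methylpenta-2,4-dienoate | CC1=C[C@@H](O)CC(C)(C)[C@H]1/C=C/C(C)=C/C(=O)OCC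
F6 | step 15 | (1R,4R)-4-[(1E,3E)-5-ethoxy-3-methyl-5-oxopenta-1,3-dien-1-yl]-3,5,5-trimethylcyclohex-2-en-1-yl 4-nitrobenzoate | CC1=C[C@H](OC(=O)c2ccc(cc2)[N+](=O)[O-])CC(C)(C)[C@H]1/C=C/C(C)=C/C(=O)OCC
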